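**Plan**
Locants are those of the target's oxolane ring: O1, C2 (3,4-dimethoxyphenyl), C3 (CH2OH), C4 (aroyl), C5. The retrosynthesis first cuts the ketone carbon–trimethoxyphenyl bond (aryl Grignard reagent plus a γ-lactone tying the C3 arm to the C4 acyl carbon), then removes the two ring-fusion hydrogens (butenolide), then cuts O1–C2 and C3–C4 together.
Enabling feature: C2–C3 plus the CH2OH carbon form a cinnamaldehyde skeleton with O1 on its β-carbon, and O1–C5–C4 plus the ketone carbon form a 3-hydroxy-2-oxopropanoate skeleton whose keto carbon (C4) is the aldol partner of C3. One oxa-Michael/aldol event therefore closes the oxolane ring.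
Forward order: oxolane ring (step 2), C3=C4 double bond, temporary butenolide ring fused on C3–C4, saturated cis-fused lactone, lactone opening by the aryl Grignard reagent, C4 epimerisation.
Stereochemistry: C2 from the amine catalyst; C3 from hydride delivery to the butenolide face anti to the C2 aryl group (this gives the contra-thermodynamic 2,3-cis relation); C4 from final base equilibration to 3,4-trans.

Key step: step 2

Assumptions: the (S)-catalyst is taken to shield the Re face of C2, as the steric model for iminium ions of this catalyst class predicts; if the sense of induction proved opposite, the (R)-catalyst would be used without other change. Compounds 1, 2, 4 and 12 (as a THF solution) are taken as commercial. Compound 3 may exist partly as hydrate or hemiketal dimer and is used as such.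

**Step 1**
Reactants: 1 lithium 3-hydroxy-2-oxopropanoate; 2 benzyl bromide
Product: 3 benzyl 3-hydroxy-2-oxopropanoate
Conditions: BnBr, n-Bu4NI (cat.), DMF, 0 °C to rt
Reagents that add atoms: 2 benzyl bromide, BrCc1ccccc1
Why: SN2 O-alkylation of the carboxylate by benzyl bromide (iodide catalysis) should give the benzyl α-keto ester without touching the un-ionised primary hydroxyl, and no stereocentre is involved.

**Step 2**
Reactants: 4 (2E)-3-(3,4-dimethoxyphenyl)prop-2-enal; 3 benzyl 3-hydroxy-2-oxopropanoate
Product: 6 benzyl (5S)-5-(3,4-dimethoxyphenyl)-4-formyl-3-hydroxyoxolane-3-carboxylate (mixture at the two other ring centres), via oxa-Michael adduct 5 (not isolated)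
Conditions: (S)-2-[diphenyl(trimethylsilyloxy)methyl]pyrrolidine (20 mol %), PhCO2H (20 mol %), CHCl3, rt
Reagents that add atoms: none
Why: Condensation of 4 with the amine should give an E-iminium ion whose Re face at C2 is shielded by the diphenyl(trimethylsilyloxy)methyl group, so that the primary hydroxyl of 3 adds to the Si face (oxa-Michael addition, O1–C2), and the enamine so formed attacks the keto carbonyl of the pyruvate unit through C3 (aldol addition, C3–C4) before hydrolysis returns the catalyst. The closest known reaction type is the diarylprolinol silyl ether catalysed oxa-Michael/aldol domino reaction of β-aryl enals with α-hydroxy ketones such as 1,3-dihydroxyacetone dimer, together with its sulfur counterpart with α-mercapto ketones. The oxolane ring closes in the aldol event by a 5-(enolexo)-exo-trig attack of the enamine carbon on the ketone. C2 (S) is set by the catalyst, whereas C3 and C4 arise under substrate control and are both erased in step 3, so their ratio does not matter. The step needs O- rather than C-alkylation of 3, 1,4- rather than 1,2-addition to 4 and aldol attack on the ketone rather than the ester, which the substrate secures through its single unhindered hydroxyl, the iminium activation of C2 and the much higher electrophilicity of the α-keto carbonyl placed to form a five-membered ring. Because the oxa-Michael addition is reversible, the ring closure is what draws the equilibrium forward, and benzoic acid keeps iminium formation and hydrolysis fast.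

**Step 3**
Reactants: 6 benzyl (5S)-5-(3,4-dimethoxyphenyl)-4-formyl-3-hydroxyoxolane-3-carboxylate
Product: 8 benzyl (5R)-5-(3,4-dimethoxyphenyl)-4-formyl-2,5-dihydrofuran-3-carboxylate (same spatial arrangement at the aryl-bearing carbon; the descriptor changes by priority only), via tertiary mesylate 7 (not isolated)
Conditions: MsCl, Et3N, CH2Cl2, −20 to 0 °C; used at once
Reagents that add atoms: none
Why: Mesylation of the tertiary hydroxyl followed by E1cB loss of methanesulfonate through the aldehyde enolate should place the double bond between C3 and C4 whatever the configuration of 6 at these centres, leaving C2 as the only stereocentre, and the low temperature and short contact with Et3N are meant to prevent γ-deprotonation at C2.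

**Step 4**
Reactants: 8 benzyl (5R)-5-(3,4-dimethoxyphenyl)-4-formyl-2,5-dihydrofuran-3-carboxylate
Product: 10 (4R)-4-(3,4-dimethoxyphenyl)-4,6-dihydro-1H,3H-furo[3,4-c]furan-1-one, via hydroxy ester 9 (not isolated)
Conditions: NaBH4, THF–MeOH, −40 °C; then camphorsulfonic acid (cat.), CH2Cl2, rt
Reagents that add atoms: none
Why: 1,2-Reduction of the aldehyde by NaBH4 at low temperature (the ester survives) should give a γ-hydroxy enoate whose cis geometry is fixed by the ring, so that acid-catalysed lactonisation closes the butenolide with loss of benzyl alcohol while C2 is untouched.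

**Step 5**
Reactants: 10 (4R)-4-(3,4-dimethoxyphenyl)-4,6-dihydro-1H,3H-furo[3,4-c]furan-1-one
Product: 11 (3aS,4S,6aS)-4-(3,4-dimethoxyphenyl)tetrahydro-1H,3H-furo[3,4-c]furan-1-one (cis-fused; aryl group on the concave face)
Conditions: Cu(OAc)2·H2O (5 mol %), 1,2-bis(diphenylphosphino)benzene (5 mol %), (EtO)2MeSiH, t-BuOH, toluene, 0 °C to rt
Reagents that add atoms: none
Why: Copper hydride conjugate reduction of the butenolide should transfer hydride to C3 (the β-carbon) from the face anti to the adjacent C2 aryl group, which sets C3 with its CH2O arm cis to the aryl group, while protonation at C4 by t-BuOH can only give the cis ring fusion, and a polar hydride is chosen because it cannot move the double bond towards the aryl ring and so cannot erase C2.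

**Step 6**
Reactants: 11 (3aS,4S,6aS)-4-(3,4-dimethoxyphenyl)tetrahydro-1H,3H-furo[3,4-c]furan-1-one; 12 3,4,5-trimethoxyphenylmagnesium bromide
Product: 14 (3aS,4S,6aS)-4-(3,4-dimethoxyphenyl)-1-(3,4,5-trimethoxyphenyl)tetrahydro-1H,3H-furo[3,4-c]furan-1-ol (anomeric mixture at the hemiketal carbon), via magnesium hemiketal alkoxide 13 (not isolated)
Conditions: 12 (1.1 equiv), THF, −78 to −40 °C; then sat. aq NH4Cl
Reagents that add atoms: 12 3,4,5-trimethoxyphenylmagnesium bromide, COc1cc([Mg]Br)cc(OC)c1OC
Why: 1,2-Addition of the aryl Grignard reagent to the lactone carbonyl should stop at the tetrahedral magnesium hemiketal alkoxide at low temperature, the usual lactone to aryl hemiketal step of furofuran lignan chemistry, so that work-up gives the hemiketal with C2, C3 and C4 unchanged.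

**Step 7**
Reactants: 14 (3aS,4S,6aS)-4-(3,4-dimethoxyphenyl)-1-(3,4,5-trimethoxyphenyl)tetrahydro-1H,3H-furo[3,4-c]furan-1-ol
Product: 16 [(3R,4S,5S)-5-(3,4-dimethoxyphenyl)-4-(hydroxymethyl)oxolan-3-yl](3,4,5-trimethoxyphenyl)methanone (CNP0271206.3), via cis keto alcohol 15 (not isolated)
Conditions: DBU (0.2 equiv), toluene, rt to 40 °C
Reagents that add atoms: none
Why: Ring–chain tautomerism of 14 exposes the aryl ketone 15, whose C4–H is the only acidic C–H, and base-mediated enolisation (epimerisation) should funnel the material to the 3,4-trans isomer, which relieves the all-cis arrangement and cannot re-close to a hemiketal because that would need a trans-fused bicyclo[3.3.0] system, while C2 and C3 carry no acidic hydrogen and keep their configuration.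

**Compound list**
1 | lithium 3-hydroxy-2-oxopropanoate | [Li+].[O-]C(=O)C(=O)CO | starting material
2 | benzyl bromide | BrCc1ccccc1 | starting material
3 | benzyl 3-hydroxy-2-oxopropanoate | OCC(=O)C(=O)OCc1ccccc1 | intermediate
4 | (2E)-3-(3,4-dimethoxyphenyl)prop-2-enal | COc1ccc(/C=C/C=O)cc1OC | starting material
5 | benzyl 3-{[(1S)-1-(3,4-dimethoxyphenyl)-3-oxopropyl]oxy}-2-oxopropanoate | COc1ccc([C@H](CC=O)OCC(=O)C(=O)OCc2ccccc2)cc1OC | intermediate
6 | benzyl (5S)-5-(3,4-dimethoxyphenyl)-4-formyl-3-hydroxyoxolane-3-carboxylate | COc1ccc([C@H]2OCC(O)(C(=O)OCc3ccccc3)C2C=O)cc1OC | intermediate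
7 | benzyl (5S)-5-(3,4-dimethoxyphenyl)-4-formyl-3-(methanesulfonyloxy)oxolane-3-carboxylate | COc1ccc([C@H]2OCC(OS(C)(=O)=O)(C(=O)OCc3ccccc3)C2C=O)cc1OC | intermediate
8 | benzyl (5R)-5-(3,4-dimethoxyphenyl)-4-formyl-2,5-dihydrofuran-3-carboxylate | COc1ccc([C@H]2OCC(C(=O)OCc3ccccc3)=C2C=O)cc1OC | intermediate
9 | benzyl (5R)-5-(3,4-dimethoxyphenyl)-4-(hydroxymethyl)-2,5-dihydrofuran-3-carboxylate | COc1ccc([C@H]2OCC(C(=O)OCc3ccccc3)=C2CO)cc1OC | intermediate
10 | (4R)-4-(3,4-dimethoxyphenyl)-4,6-dihydro-1H,3H-furo[3,4-c]furan-1-one | COc1ccc([C@H]2OCC3=C2COC3=O)cc1OC | intermediate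
11 | (3aS,4S,6aS)-4-(3,4-dimethoxyphenyl)tetrahydro-1H,3H-furo[3,4-c]furan-1-one | COc1ccc([C@H]2OC[C@H]3C(=O)OC[C@@H]23)cc1OC | intermediate
12 | 3,4,5-trimethoxyphenylmagnesium bromide | COc1cc([Mg]Br)cc(OC)c1OC | starting material
13 | bromomagnesium (3aS,4S,6aS)-4-(3,4-dimethoxyphenyl)-1-(3,4,5-trimethoxyphenyl)tetrahydro-1H,3H-furo[3,4-c]furan-1-olate | COc1ccc([C@H]2OC[C@H]3C(O[Mg]Br)(c4cc(OC)c(OC)c(OC)c4)OC[C@@H]23)cc1OC | intermediate
14 | (3aS,4S,6aS)-4-(3,4-dimethoxyphenyl)-1-(3,4,5-trimethoxyphenyl)tetrahydro-1H,3H-furo[3,4-c]furan-1-ol | COc1ccc([C@H]2OC[C@H]3C(O)(c4cc(OC)c(OC)c(OC)c4)OC[C@@H]23)cc1OC | intermediate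
15 | [(3S,4S,5S)-5-(3,4-dimethoxyphenyl)-4-(hydroxymethyl)oxolan-3-yl](3,4,5-trimethoxyphenyl)methanone | COc1ccc([C@H]2OC[C@@H](C(=O)c3cc(OC)c(OC)c(OC)c3)[C@H]2CO)cc1OC | intermediate
16 | [(3R,4S,5S)-5-(3,4-dimethoxyphenyl)-4-(hydroxymethyl)oxolan-3-yl](3,4,5-trimethoxyphenyl)methanone | COc1ccc([C@H]2OC[C@H](C(=O)c3cc(OC)c(OC)c(OC)c3)[C@H]2CO)cc1OC | target

**Totals**
Total step count: 7. Longest linear sequence: 7 steps (1, 3, 6, 8, 10, 11, 14, 16).

**Steps most likely to fail**

Step 2. Process at risk: self-condensation or enolisation of keto ester 3 under amine catalysis, or erosion of enantioselectivity through reversible oxa-Michael addition ahead of a slow aldol closure. The fallback brings in the oxidation pattern after the ring is made, using the α-hydroxy ketone for which this domino reaction has its closest precedent. It sets out from 4 and returns at 11. Compound 4 and commercial 1,3-dihydroxyacetone dimer, under the conditions of step 2, should give the bicyclic hemiacetal (6S)-6-(3,4-dimethoxyphenyl)tetrahydro-1H,3H-furo[3,4-c]furan-1,3a-diol F1, in which the second hydroxymethyl group traps the aldehyde. PhI(OAc)2 with catalytic TEMPO oxidises the lactol to the hydroxy lactone (6S)-6-(3,4-dimethoxyphenyl)-3a-hydroxytetrahydro-1H,3H-furo[3,4-c]furan-1-one F2. MsCl/Et3N eliminates the β-hydroxyl (E1cB) to the butenolide (6R)-6-(3,4-dimethoxyphenyl)-4,6-dihydro-1H,3H-furo[3,4-c]furan-1-one F3, whose C2–H is not vinylogous to the carbonyl. H2 over Rh/Al2O3 adds to the face anti to the aryl group and gives the cis-fused lactone (3aS,6S,6aR)-6-(3,4-dimethoxyphenyl)tetrahydro-1H,3H-furo[3,4-c]furan-1-one F4. LiAlH4 gives the diol [(2S,3S,4R)-2-(3,4-dimethoxyphenyl)oxolane-3,4-diyl]dimethanol F5. PhI(OAc)2 with catalytic TEMPO then oxidises the less hindered hydroxymethyl group (the one remote from the cis aryl group) and the lactol that follows, which closes the lactone on the C4 arm and gives 11.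

Step 5. Process at risk: no hydride transfer to the fully substituted β-carbon of 10, or attack on the lactone carbonyl instead. The fallback leaves polar hydride chemistry for surface-mediated syn addition of dihydrogen. It sets out from 10 and returns at 11: hydrogenation over Rh/Al2O3 (H2, EtOAc, rt), with the catalyst binding the face anti to the C2 aryl group. Rhodium is preferred to palladium to limit hydrogenolysis of the allylic, benzylic C2–O1 bond and migration of the double bond. No new compound arises.

Step 7. Process at risk: the equilibrium resting on the side of the cyclic hemiketal, or β-elimination of the ring oxygen from the C4 enolate on prolonged base treatment. The fallback removes the hemiketal sink with a protecting group. It sets out from 14 and returns at 16. TBSCl/imidazole (DMF) silylates the primary hydroxyl of the open tautomer to give [(3S,4S,5S)-4-({[tert-butyl(dimethyl)silyl]oxy}methyl)-5-(3,4-dimethoxyphenyl)oxolan-3-yl](3,4,5-trimethoxyphenyl)methanone F6. DBU (toluene, rt) equilibrates C4 to the 3,4-trans ketone [(3R,4S,5S)-4-({[tert-butyl(dimethyl)silyl]oxy}methyl)-5-(3,4-dimethoxyphenyl)oxolan-3-yl](3,4,5-trimethoxyphenyl)methanone F7. Bu4NF buffered with AcOH (THF, 0 °C) removes the silyl group to give 16.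

**Further compounds**
F1 | step 2 | (6S)-6-(3,4-dimethoxyphenyl)tetrahydro-1H,3H-furo[3,4-c]furan-1,3a-diol | COc1ccc([C@H]2OCC3(O)COC(O)C23)cc1OC
F2 | step 2 | (6S)-6-(3,4-dimethoxyphenyl)-3a-hydroxytetrahydro-1H,3H-furo[3,4-c]furan-1-one | COc1ccc([C@H]2OCC3(O)COC(=O)C23)cc1OC
F3 | step 2 | (6R)-6-(3,4-dimethoxyphenyl)-4,6-dihydro-1H,3H-furo[3,4-c]furan-1-one | COc1ccc([C@H]2OCC3=C2C(=O)OC3)cc1OC
F4 | step 2 | (3aS,6S,6aR)-6-(3,4-dimethoxyphenyl)tetrahydro-1H,3H-furo[3,4-c]furan-1-one | COc1ccc([C@H]2OC[C@H]3COC(=O)[C@@H]23)cc1OC
F5 | step 2 | [(2S,3S,4R)-2-(3,4-dimethoxyphenyl)oxolane-3,4-diyl]dimethanol | COc1ccc([C@H]2OC[C@@H](CO)[C@H]2CO)cc1OC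
F0 | step 5 | none | none
F6 | step 7 | [(3S,4S,5S)-4-({[tert-butyl(dimethyl)silyl]oxy}methyl)-5-(3,4-dimethoxyphenyl)oxolan-3-yl](3,4,5-trimethoxyphenyl)methanone | COc1ccc([C@H]2OC[C@@H](C(=O)c3cc(OC)c(OC)c(OC)c3)[C@H]2CO[Si](C)(C)C(C)(C)C)cc1OC
F7 | step 7 | [(3R,4S,5S)-4-({[tert-butyl(dimethyl)silyl]oxy}methyl)-5-(3,4-dimethoxyphenyl)oxolan-3-yl](3,4,5-trimethoxyphenyl)methanone | COc1ccc([C@H]2OC[C@H](C(=O)c3cc(OC)c(OC)c(OC)c3)[C@H]2CO[Si](C)(C)C(C)(C)C)cc1OC
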